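Numbering as in labdanes: ring A = C1–C5 + C10, ring B = C5–C10, C17 on C8, C18 (acid) and C19 (methyl) on C4, C20 on C10, side chain C11–C13; α is the face opposite to C20.
Both acids come from primary alcohols (C13, C18). 8α-O and 9α-H come from one syn hydroboration of a C8=C9 alkene, and the C9–C11 bond from an allyl coupling at a C9 enol triflate.
Key disconnection: C3–C4 of ring A, by Pd(0) vinylborylation (6-exo Heck carbopalladation, then C18–B bond formation) of a (Z)-1-iodo-1,6-diene. This closes ring A, builds quaternary C4 and marks C18 for the acid.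
Enabling feature: on ring B the isopropenyl group at C5 (C4=C18, C19) and the (Z)-3-iodoallyl arm at quaternary C10 (C1–C3) are vicinal, trans and diequatorial. C4 becomes fully substituted on insertion, so Pd on C18 has no β-hydrogen and waits for boron.
Ring order: ring B is the ring of (R)-carvone (all ten carbons kept, C5 from the chiral pool, C10 by two α'-alkylations); ring A is closed last, in step 5.
Key step: step 5

Remark: compounds 1 and 4 are taken as commercially available.

Step 1
Reactants: 1 ethyl (Z)-3-iodoacrylate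
Product: 2 (Z)-3-iodoprop-2-en-1-ol
Conditions: DIBAL-H (2.2 equiv), CH2Cl2, −78 to 0 °C; aq. Rochelle salt
Reagents that add atoms: none
Why: DIBAL-H reduction of the ester to the allylic alcohol, which at low temperature should leave the C–I bond and the Z geometry untouched.

Step 2
Reactants: 2 (Z)-3-iodoprop-2-en-1-ol
Product: 3 (Z)-3-bromo-1-iodoprop-1-ene
Conditions: CBr4, PPh3, CH2Cl2, 0 °C
Reagents that add atoms: carbon tetrabromide, BrC(Br)(Br)Br
Why: Appel reaction; the neutral SN2 displacement at the primary allylic carbon should keep the Z-alkenyl iodide intact.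

Step 3
Reactants: 4 (R)-(−)-carvone
Product: 6 6-methylcarvone (C6 epimers), via lithium dienolate of carvone 5 (not isolated)
Conditions: LDA (1.05 equiv), THF, −78 °C; MeI, −78 to 0 °C
Reagents that add atoms: lithium diisopropylamide, [Li+].CC(C)[N-]C(C)C (Li of 5); iodomethane, CI
Why: Kinetic α'-deprotonation and enolate alkylation bring in C20; the configuration of the new centre does not matter because it is planarized again in step 4.

Step 4
Reactants: 6 6-methylcarvone (C6 epimers); 3 (Z)-3-bromo-1-iodoprop-1-ene
Product: 8 (5S,6S)-6-[(Z)-3-iodoallyl]-6-methylcarvone, via lithium dienolate of 6-methylcarvone 7 (not isolated)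
Conditions: LDA, THF, −78 °C; 3, DMPU, −78 °C to rt
Reagents that add atoms: lithium diisopropylamide, [Li+].CC(C)[N-]C(C)C (Li of 7)
Why: Enolate alkylation with the allylic bromide; both epimers of 6 give the same planar dienolate, which should be attacked anti to the C5 isopropenyl group and so set quaternary C10 with C20 cis and the C1–C3 arm trans to the isopropenyl group.

Step 5
Reactants: 8 (5S,6S)-6-[(Z)-3-iodoallyl]-6-methylcarvone
Product: 9 bicyclic dienone boronate (ring A closed)
Conditions: Pd2(dba)3 (2.5 mol %), dppf (6 mol %), B2pin2 (2 equiv), KOAc (3 equiv), 1,4-dioxane, 80 °C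
Reagents that add atoms: bis(pinacolato)diboron, CC1(C)OB(OC1(C)C)B1OC(C)(C)C(C)(C)O1
Why: Pd(0) inserts into the (Z)-C3–I bond with retention, the alkenyl-Pd adds syn across the isopropenyl alkene C4=C18 so that C3 bonds to C4, and the resulting C18–Pd species, which has no β-hydrogen because C4 is now quaternary, is transmetalated by acetate-activated B2pin2 and reductively eliminates the C18–B bond. The closest known reaction type is the Pd-catalysed vinylborylation (domino Heck/borylation), with the related carboiodination, of (Z)-1-iodo-1,6-dienes, which builds six-membered rings carrying a CH2X group on a new quaternary carbon. Ring A closes in the 6-exo-trig mode, since the 7-endo alternative would need attack at the terminal CH2 and is disfavoured for a 1,1-disubstituted alkene on a tether of this length. The only new stereocentre, C4, is controlled by C5 and C10: both arms sit equatorial on the half-chair of ring B (C20 axial), the alkene must lie parallel to the C3–Pd bond, and the Pd-bearing CH2 should take the open pseudo-equatorial sector next to H-5 while the smaller C19 methyl turns towards C10, giving 4α-CH2B and 4β-CH3 on a trans ring fusion already fixed by C5 and C10. The step needs insertion to outrun direct borylation of the alkenyl-Pd and needs chemoselectivity over the enone: the gauche diequatorial arms hold C3 within bonding distance of C4, and the C7=C8 alkene is trisubstituted, electron-poor and out of reach of the tether.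

Step 6
Reactants: 9 bicyclic dienone boronate
Product: 10 bicyclic ketone boronate (C8 epimers)
Conditions: H2 (1 atm), 10% Pd/C, EtOAc, rt
Reagents that add atoms: none
Why: Heterogeneous catalytic hydrogenation saturates C2=C3 and the enone C7=C8 while sparing ketone and boronate; the C8 epimer mixture is harmless because C8 is planarized in step 7.

Step 7
Reactants: 10 bicyclic ketone boronate
Product: 12 C9 enol triflate, via lithium enolate of ketone 11 (not isolated)
Conditions: LDA, THF, −78 to 0 °C; PhNTf2, 0 °C to rt
Reagents that add atoms: lithium diisopropylamide, [Li+].CC(C)[N-]C(C)C (Li of 11); N-phenylbis(trifluoromethanesulfonimide), O=S(=O)(N(c1ccccc1)S(=O)(=O)C(F)(F)F)C(F)(F)F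
Why: Enol triflate formation; the ketone has a single α-hydrogen (at C8, since C10 is quaternary), so only the C8=C9 enolate can form, as with 2,2,6-trimethylcyclohexanone.

Step 8
Reactants: 12 C9 enol triflate
Product: 13 C9-allyl C8=C9 alkene boronate
Conditions: allylSnBu3, Pd(PPh3)4 (5 mol %), LiCl (3 equiv), THF, reflux
Reagents that add atoms: allyltributylstannane, C=CC[Sn](CCCC)(CCCC)CCCC
Why: LiCl-promoted Stille coupling of the enol triflate installs C11–C13 at C9; the neopentyl pinacol boronate should not transmetalate under these base-free conditions.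

Step 9
Reactants: 13 C9-allyl C8=C9 alkene boronate
Product: 16 8α,13,18-triol, via B-alkyl-9-BBN adduct 14 (not isolated), via triborylated intermediate 15 (not isolated)
Conditions: 9-BBN (1.1 equiv), THF, rt; BH3·THF (3 equiv), 0 to 40 °C; NaOH, H2O2, 0 °C to rt
Reagents that add atoms: 9-borabicyclo[3.3.1]nonane, B1C2CCCC1CCC2 (B of 14 and 15); borane, B (B of 15); hydrogen peroxide, OO
Why: Hydroboration–oxidation; 9-BBN takes the terminal alkene anti-Markovnikov, BH3 should then add syn to C8=C9 from the α face (the β face is shielded by axial C20) with boron on the less crowded C8, and alkaline peroxide oxidizes all three C–B bonds with retention, setting 8α-OH and 9α-H and unmasking C18–OH.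

Step 10
Reactants: 16 8α,13,18-triol
Product: 17 8α,13,18-triacetate
Conditions: Ac2O (excess), Et3N, DMAP, CH2Cl2, rt to 40 °C
Reagents that add atoms: acetic anhydride, CC(=O)OC(C)=O
Why: DMAP-catalysed acylation driven to completion at the hindered tertiary 8α-OH; the basic medium avoids ionization at C8 and ether formation with C13–OH.

Step 11
Reactants: 17 8α,13,18-triacetate
Product: 18 8α-acetoxy-13,18-diol
Conditions: K2CO3 (cat.), MeOH, 0 °C to rt
Reagents that add atoms: none
Why: Base-catalysed transesterification (methanolysis) should remove the two primary acetates and leave the much more hindered tertiary 8α-acetate.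

Step 12
Reactants: 18 8α-acetoxy-13,18-diol
Product: 20 CNP0196050.1 (8α-acetoxy-14,15,16-trinorlabdane-13,18-dioic acid), via dialdehyde 19 (not isolated)
Conditions: TEMPO (20 mol %), PhI(OAc)2 (4.5 equiv), MeCN/H2O 1:1, rt
Reagents that add atoms: water, O
Why: Oxoammonium (TEMPO) oxidation with PhI(OAc)2 in aqueous acetonitrile takes both primary alcohols through the aldehyde hydrates to the acids under near-neutral conditions that spare the tertiary acetate and touch no stereocentre.

Compound list
1 | ethyl (Z)-3-iodoacrylate | CCOC(=O)/C=C\I | starting material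
2 | (Z)-3-iodoprop-2-en-1-ol | OC/C=C\I | intermediate
3 | (Z)-3-bromo-1-iodoprop-1-ene | BrC/C=C\I | intermediate
4 | (R)-(−)-carvone | CC1=CC[C@@H](C(C)=C)CC1=O | starting material
5 | lithium cross-conjugated dienolate of carvone (deprotonated at the α'-CH2) | CC1=CC[C@@H](C(C)=C)C=C1[O-].[Li+] | intermediate
6 | (5R)-2,6-dimethyl-5-(prop-1-en-2-yl)cyclohex-2-en-1-one, 6-methylcarvone, both C6 epimers | CC1=CC[C@@H](C(C)=C)C(C)C1=O | intermediate
7 | lithium dienolate of 6-methylcarvone | CC1=CC[C@@H](C(C)=C)C(C)=C1[O-].[Li+] | intermediate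
8 | (5S,6S)-6-[(Z)-3-iodoprop-2-enyl]-2,6-dimethyl-5-(prop-1-en-2-yl)cyclohex-2-en-1-one; iodoallyl trans, methyl cis to isopropenyl | CC1=CC[C@@H](C(C)=C)[C@](C)(C/C=C\I)C1=O | intermediate
9 | trans-fused bicyclic dienone (5α-H, 10β-CH3) with C2=C3, C7=C8, C9=O, 4β-CH3 and 4α-CH2Bpin | CC1=CC[C@@H]2[C@](C)(CC=C[C@@]2(C)CB3OC(C)(C)C(C)(C)O3)C1=O | intermediate
10 | saturated trans-decalin C9 ketone with 4α-CH2Bpin, both C8 epimers | CC1CC[C@@H]2[C@](C)(CCC[C@@]2(C)CB3OC(C)(C)C(C)(C)O3)C1=O | intermediate
11 | lithium C8=C9 enolate of 10 | CC=1CC[C@@H]2[C@](C)(CCC[C@@]2(C)CB3OC(C)(C)C(C)(C)O3)C=1[O-].[Li+] | intermediate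
12 | C9 enol triflate (C8=C9) with 4α-CH2Bpin | CC=1CC[C@@H]2[C@](C)(CCC[C@@]2(C)CB3OC(C)(C)C(C)(C)O3)C=1OS(=O)(=O)C(F)(F)F | intermediate
13 | 9-allyl C8=C9 alkene with 4α-CH2Bpin | CC=1CC[C@@H]2[C@](C)(CCC[C@@]2(C)CB3OC(C)(C)C(C)(C)O3)C=1CC=C | intermediate
14 | adduct of 13 with 9-BBN at C13 | CC=1CC[C@@H]2[C@](C)(CCC[C@@]2(C)CB3OC(C)(C)C(C)(C)O3)C=1CCCB4C5CCCC4CCC5 | intermediate
15 | 8α-boryl-9α-H compound carrying boron at C8, C13 and C18 | B[C@]1(C)CC[C@@H]2[C@](C)(CCC[C@@]2(C)CB3OC(C)(C)C(C)(C)O3)[C@H]1CCCB4C5CCCC4CCC5 | intermediate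
16 | 14,15,16-trinorlabdane-8α,13,18-triol | O[C@]1(C)CC[C@@H]2[C@](C)(CCC[C@@]2(C)CO)[C@H]1CCCO | intermediate
17 | 8α,13,18-triacetoxy-14,15,16-trinorlabdane | CC(=O)O[C@]1(C)CC[C@@H]2[C@](C)(CCC[C@@]2(C)COC(C)=O)[C@H]1CCCOC(C)=O | intermediate
18 | 8α-acetoxy-14,15,16-trinorlabdane-13,18-diol | CC(=O)O[C@]1(C)CC[C@@H]2[C@](C)(CCC[C@@]2(C)CO)[C@H]1CCCO | intermediate
19 | 8α-acetoxy-14,15,16-trinorlabdane-13,18-dial | CC(=O)O[C@]1(C)CC[C@@H]2[C@](C)(CCC[C@@]2(C)C=O)[C@H]1CCC=O | intermediate
20 | CNP0196050.1, 8α-acetoxy-14,15,16-trinorlabdane-13,18-dioic acid | CC(=O)O[C@]1(C)CC[C@@H]2[C@](C)(CCC[C@@]2(C)C(=O)O)[C@H]1CCC(=O)O | target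

Total step count: 12. Longest linear sequence: 11 steps (1, 2, 4–12); 10 steps from carvone (3–12).

Steps most likely to fail

Step 5. The alkenyl-palladium species may be borylated before it inserts, or the neopentyl palladium species may migrate through a 3-exo closure onto the new C2=C3 bond. The fallback forms the same C3–C4 bond from an enolate instead of an alkene.
- From 8, mCPBA (CH2Cl2, 0 °C) should epoxidize only the isopropenyl group to the isopropenyl epoxide F1 (both epimers).
- A Meinwald rearrangement (BF3·OEt2, CH2Cl2, −78 °C) should give the α-branched aldehyde F2 (both C4 epimers).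
- A Pd-catalysed intramolecular α-alkenylation of the aldehyde enolate (Pd(OAc)2, BINAP, Cs2CO3, THF, 70 °C) should give the ring-closed enone aldehyde F3. The planar enolate funnels both epimers to 4α-CHO and 4β-CH3 through allylic strain.
- Hydrogenation (H2, Pd/C) leads to the saturated keto aldehyde F4.
- Aldehyde-selective reduction (NaBH4, MeOH, −78 °C) leads to the hydroxy ketone F5.
- Iodination (I2, PPh3, imidazole) leads to the neopentyl iodide F6.
- Cu-catalysed borylation (CuI, PPh3, LiOMe, B2pin2, DMF, rt) brings the material back to the route at 10.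

Step 9. Borane may add slowly or with the wrong regiochemistry to the hindered tetrasubstituted alkene, or the tertiary borane may migrate on warming. The fallback replaces syn hydroboration by allylic oxygenation and directed hydrogenation.
- From 13, 9-BBN alone followed by NaOH/H2O2 (through 14) should give the C8=C9 unsaturated 13,18-diol F7.
- A Schenck ene reaction (O2, tetraphenylporphyrin, hν, CH2Cl2) should attack the α face and abstract a C11 hydrogen, which is geminal to the bulky C10 substituent, to give the 8α-hydroperoxide F8.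
- PPh3 reduces this to the 8α-hydroxy C9=C11 allylic alcohol F9 (alkene geometry not controlled).
- Hydroxyl-directed hydrogenation with [Ir(cod)(PCy3)(py)]PF6 (H2, CH2Cl2) should deliver hydrogen to C9 from the α face and return to the route at 16.

Step 11. The tertiary acetate may be lost, or the neopentyl C18 acetate may be cleaved incompletely. The fallback uses orthogonal protection instead of kinetic discrimination and bypasses 17.
- From 16, TBSCl (2.2 equiv) and imidazole in DMF should silylate only the primary alcohols to the 13,18-bis(silyl ether) F10.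
- Ac2O/DMAP/Et3N gives the 8α-acetate bis(silyl ether) F11.
- TBAF buffered with AcOH (THF, rt) returns to the route at 18.

Further compounds
F1 | step 5 | isopropenyl epoxide of 8 (both oxirane epimers) | CC1=CC[C@@H](C2(C)CO2)[C@](C)(C/C=C\I)C1=O
F2 | step 5 | α-branched aldehyde, 2-substituted propanal (both C4 epimers) | CC1=CC[C@@H](C(C)C=O)[C@](C)(C/C=C\I)C1=O
F3 | step 5 | ring-closed enone aldehyde, 4α-CHO, 4β-CH3, C2=C3, C7=C8, C9=O | CC1=CC[C@@H]2[C@](C)(CC=C[C@@]2(C)C=O)C1=O
F4 | step 5 | saturated keto aldehyde (C8 epimers) | CC1CC[C@@H]2[C@](C)(CCC[C@@]2(C)C=O)C1=O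
F5 | step 5 | hydroxy ketone, 4α-CH2OH (C8 epimers) | CC1CC[C@@H]2[C@](C)(CCC[C@@]2(C)CO)C1=O
F6 | step 5 | neopentyl iodide, 4α-CH2I (C8 epimers) | CC1CC[C@@H]2[C@](C)(CCC[C@@]2(C)CI)C1=O
F7 | step 9 | C8=C9 unsaturated 13,18-diol | CC=1CC[C@@H]2[C@](C)(CCC[C@@]2(C)CO)C=1CCCO
F8 | step 9 | 8α-hydroperoxide with C9=C11 alkene | OO[C@]1(C)CC[C@@H]2[C@](C)(CCC[C@@]2(C)CO)C1=CCCO
F9 | step 9 | 8α-hydroxy C9=C11 allylic alcohol | O[C@]1(C)CC[C@@H]2[C@](C)(CCC[C@@]2(C)CO)C1=CCCO
F10 | step 11 | 13,18-bis(tert-butyldimethylsilyl ether) of 16 | O[C@]1(C)CC[C@@H]2[C@](C)(CCC[C@@]2(C)CO[Si](C)(C)C(C)(C)C)[C@H]1CCCO[Si](C)(C)C(C)(C)C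
F11 | step 11 | 8α-acetate of the bis(silyl ether) | CC(=O)O[C@]1(C)CC[C@@H]2[C@](C)(CCC[C@@]2(C)CO[Si](C)(C)C(C)(C)C)[C@H]1CCCO[Si](C)(C)C(C)(C)C
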